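The route rests on cutting the C9–C10 bond (longipinane numbering), where the free carbinol meets the quaternary cyclobutane carbon. The last step closes the seven-membered ring by a cobalt-hydride/chromium reductive alkene–aldehyde coupling. Hydrogen-atom transfer turns an exocyclic C10 methylene into the C10 methyl group and a tertiary C10 nucleophile, which adds to the C9 aldehyde and creates both stereocentres and the only free hydroxyl. It exploits that C5 and C10 are the two one-carbon bridges of the bicyclo[3.1.1]heptenone, so the C5 side chain overhangs C10. The precursor, a 6-methylenebicyclo[3.1.1]heptenone already bearing both esters, comes from an intramolecular vinylketene [2+2] cycloaddition.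

Key step: step 15

Remark: longipinane locants are kept for all intermediates: C1 ketone, C2=C3(CH3), C4, C5, C6(CH3)2, C7 angelate, C8 2-methylbutanoate, C9 OH, C10 CH3, C11. The cyclobutane is C4–C5–C11–C10 and the three-carbon bridge is C1–C2–C3. The C8 acyl group is taken as (R)-2-methylbutanoyl, as drawn.

Step 1
Reactants: 1 (R)-solketal; 2 3-methylbuta-1,2-diene
Product: 3 (1S)-1-[(4S)-2,2-dimethyl-1,3-dioxolan-4-yl]-2,2-dimethylbut-3-en-1-ol
Conditions: [Ir(cod)Cl]2 (2.5 mol%), SEGPHOS (5 mol%, antipode giving the 7S carbinol), 4-chloro-3-nitrobenzoic acid (10 mol%), Cs2CO3 (20 mol%), toluene, 60 °C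
Reagents that add atoms: none
Why: Iridium-catalysed carbonyl reverse prenylation by hydrogen auto-transfer: 1 is dehydrogenated to the aldehyde and the hydride turns 2 into a 1,1-dimethylallyl iridium species that adds through its substituted terminus in a closed chair transition state, so C6 becomes quaternary, C7 is set as S by the ligand and C8 comes unchanged from 1.

Step 2
Reactants: 3 reverse-prenyl alcohol; 4 angelic acid
Product: 6 C7 angelate of 3, via mixed anhydride 5 (not isolated)
Conditions: 4, 2,4,6-trichlorobenzoyl chloride, Et3N, toluene, 23 °C; then 3, 80 °C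
Reagents that add atoms: none
Why: Yamaguchi-type mixed-anhydride esterification run without a nucleophilic catalyst should acylate the hindered C7 hydroxyl while the Z geometry of the angelate is kept.

Step 3
Reactants: 6 angelate; 7 (E)-but-2-enal
Product: 8 (E)-enal (C1 aldehyde, C11=C5 double bond)
Conditions: second-generation Hoveyda–Grubbs catalyst (10 mol%), 7 (5 equiv), CH2Cl2, 40 °C
Reagents that add atoms: none
Why: Olefin cross-metathesis of the hindered vinyl group, which cannot homodimerise, with an excess of the enal partner should give the E enal, the trisubstituted electron-poor angelate being inert.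

Step 4
Reactants: 9 methyl 3-methylbut-2-enoate
Product: 11 silyl dienol ether, via lithium dienolate 10 (not isolated)
Conditions: LDA, THF/DMPU, −78 °C; TBSCl
Reagents that add atoms: tert-butyldimethylsilyl chloride CC(C)(C)[Si](C)(C)Cl
Why: Gamma-deprotonation of the senecioate and O-silylation of the extended enolate is the standard entry to a vinylogous Mukaiyama donor.

Step 5
Reactants: 8 enal; 11 silyl dienol ether
Product: 12 methyl (2E,5R,6E,9S)-dienoate with the C1 OTBS group
Conditions: chiral 3,3'-bis[3,5-bis(trifluoromethyl)phenyl]-1,1'-binaphthalene-2,2'-disulfonimide (5 mol%, antipode giving the 1R ether), Et2O, −78 °C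
Reagents that add atoms: none
Why: Catalytic asymmetric vinylogous Mukaiyama aldol reaction with silyl transfer: the silylated disulfonimide activates the enal, the dienolate attacks through its gamma carbon (C2), and the catalyst sets the temporary C1 stereocentre as R independently of the remote C7 and C8 centres.

Step 6
Reactants: 12 methyl ester
Product: 13 dienoic acid
Conditions: LiOH, THF/MeOH/H2O, 23 °C; then dilute HCl to pH 4, 0 °C
Reagents that add atoms: lithium hydroxide [Li+].[OH-]
Why: Saponification should pick the unhindered methyl ester, because the angelate sits on a secondary carbinol flanked by a quaternary carbon.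

Step 7
Reactants: 13 dienoic acid
Product: 16 bicyclic C10 cyclobutanone, via acid chloride 14 (not isolated), via vinylketene 15 (not isolated)
Conditions: 1-chloro-N,N,2-trimethylprop-1-en-1-amine, CH2Cl2, 0 °C; then slow addition to Et3N, toluene, 110 °C, high dilution
Reagents that add atoms: none
Why: Dehydrochlorination of the E acid chloride at the methyl group cis to the acyl group gives vinylketene 15, whose intramolecular thermal [2+2] cycloaddition is suprafacial on the E alkene (C5 chain anti to the new three-carbon bridge), bonds the ketene carbonyl carbon C10 to C11 because positive charge builds up at C5 away from the silyloxy-bearing C1 and because C5 is neopentyl, and takes the alkene face that leaves the C1 hydrogen anti to the forming C10–C11 bond, which sets C4, C5 and C11.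

Step 8
Reactants: 16 cyclobutanone
Product: 17 C10 methylene compound
Conditions: Ph3PCH3Br, KOtBu, THF, 0 to 23 °C
Reagents that add atoms: methyltriphenylphosphonium bromide C[P+](c1ccccc1)(c1ccccc1)c1ccccc1.[Br-]
Why: Wittig methylenation of the strained, non-enolisable cyclobutanone should be much faster than any attack on the hindered ester.

Step 9
Reactants: 17 silyl ether
Product: 18 C1 alcohol
Conditions: HF·pyridine, THF/pyridine, 0 to 23 °C
Reagents that add atoms: none
Why: Buffered fluoride desilylation frees the C1 alcohol without touching the acetonide or the angelate.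

Step 10
Reactants: 18 C1 alcohol
Product: 20 conjugated enone, via deconjugated ketone 19 (not isolated)
Conditions: Dess–Martin periodinane, CH2Cl2, 0 °C; then DBU (0.2 equiv), 23 °C
Reagents that add atoms: none
Why: Dess–Martin oxidation gives the beta,gamma-unsaturated ketone 19 and base-catalysed conjugation moves the C3 exocyclic double bond into the ring, the bridgeheads being unable to enolise, so only the verbenone-type enone can form.

Step 11
Reactants: 20 acetonide
Product: 21 C8,C9 diol
Conditions: AcOH/H2O (4:1), 40 °C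
Reagents that add atoms: none
Why: Mild acid hydrolysis of the terminal acetonide, which the enone, the C10 methylene group and the ester should tolerate.

Step 12
Reactants: 21 diol
Product: 22 C9 triethylsilyl ether
Conditions: TESCl (1.05 equiv), imidazole, CH2Cl2, −20 °C
Reagents that add atoms: triethylsilyl chloride CC[Si](Cl)(CC)CC
Why: Steric differentiation: the primary C9 hydroxyl is silylated much faster than the secondary C8 hydroxyl.

Step 13
Reactants: 22 C8 alcohol; 23 (R)-2-methylbutanoic acid
Product: 25 C7,C8 diester, via mixed anhydride 24 (not isolated)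
Conditions: 23, 2,4,6-trichlorobenzoyl chloride, Et3N, toluene, 23 °C; then 22, DMAP (0.2 equiv), 23 °C
Reagents that add atoms: none
Why: Yamaguchi esterification of the only free hydroxyl, under conditions that should not enolise the alpha stereocentre of the acid.

Step 14
Reactants: 25 triethylsilyl ether
Product: 26 C9 aldehyde
Conditions: (COCl)2, DMSO, CH2Cl2, −78 to −40 °C; then Et3N, −78 to 0 °C
Reagents that add atoms: none
Why: Swern conditions cleave and oxidise primary triethylsilyl ethers directly, so the aldehyde is reached in one operation and no free hydroxy ester is exposed to acyl migration.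

Step 15
Reactants: 26 C9 aldehyde with C10 methylene
Product: 28 target CNP0206166.1, via alkylchromium dichloride 27 (not isolated)
Conditions: Co(salen) (10 mol%; salen = N,N'-bis(3,5-di-tert-butylsalicylidene)-1,2-cyclohexanediamine dianion), CrCl3(thf)3 (1.5 equiv), PhSiH3 (2 equiv), THF, 23 °C, 0.01 M; aqueous work-up
Reagents that add atoms: none
Why: A trivalent cobalt hydride formed from Co(salen), CrCl3 and PhSiH3 transfers a hydrogen atom to the CH2 terminus of the strained C10 methylene, which creates the C10 methyl group and a tertiary cyclobutyl radical; divalent chromium traps it as alkylchromium 27, which adds to the C9 aldehyde. The closest known reaction type is the branch-selective cobalt/chromium hydrogen-atom-transfer coupling of 1,1-disubstituted alkenes with aldehydes, a radical-polar-crossover form of the Nozaki–Hiyama–Kishi reaction, used here intramolecularly. The seven-membered ring C5–C6–C7–C8–C9–C10–C11 closes in the 7-exo-trig mode on the carbonyl carbon. C10 is controlled by the tether, because the C5 chain stands 1,3-cis on the cyclobutane face away from the enone bridge and can reach only that face, reversible C–Cr homolysis feeding the reactive epimer; C9 is controlled by a polar Felkin–Anh arrangement with the C8 acyloxy group anti to the incoming C10 and both esters pseudo-equatorial, which places the new hydroxyl cis to the C8 ester. The step needs hydrogen-atom transfer to the methylene and not to the enone or the angelate, secured because these are trisubstituted and electron-poor, and addition to the aldehyde only, secured by the carbonyl selectivity of organochromium reagents.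

Compound list
1 | (R)-solketal, [(4R)-2,2-dimethyl-1,3-dioxolan-4-yl]methanol | OC[C@@H]1COC(C)(C)O1 | starting material
2 | 3-methylbuta-1,2-diene | CC(C)=C=C | starting material
3 | (1S)-1-[(4S)-2,2-dimethyl-1,3-dioxolan-4-yl]-2,2-dimethylbut-3-en-1-ol | C=CC(C)(C)[C@H](O)[C@@H]1COC(C)(C)O1 | intermediate
4 | angelic acid, (Z)-2-methylbut-2-enoic acid | C/C=C(/C)C(=O)O | starting material
5 | angelic 2,4,6-trichlorobenzoic anhydride | C/C=C(/C)C(=O)OC(=O)c1c(Cl)cc(Cl)cc1Cl | intermediate
6 | (1S)-1-[(4S)-2,2-dimethyl-1,3-dioxolan-4-yl]-2,2-dimethylbut-3-enyl (Z)-2-methylbut-2-enoate | C/C=C(/C)C(=O)O[C@H]([C@@H]1COC(C)(C)O1)C(C)(C)C=C | intermediate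
7 | (E)-but-2-enal | C/C=C/C=O | starting material
8 | (1S,3E)-1-[(4S)-2,2-dimethyl-1,3-dioxolan-4-yl]-2,2-dimethyl-5-oxopent-3-enyl (Z)-2-methylbut-2-enoate | C/C=C(/C)C(=O)O[C@H]([C@@H]1COC(C)(C)O1)C(C)(C)/C=C/C=O | intermediate
9 | methyl 3-methylbut-2-enoate | COC(=O)C=C(C)C | starting material
10 | lithium dienolate of 9 | [Li+].COC([O-])=CC(C)=C | intermediate
11 | tert-butyl[(1-methoxy-3-methylbuta-1,3-dienyl)oxy]dimethylsilane (ketene acetal geometry inconsequential) | COC(O[Si](C)(C)C(C)(C)C)=CC(C)=C | intermediate
12 | methyl (2E,5R,6E,9S)-5-(tert-butyldimethylsilyloxy)-9-[(4S)-2,2-dimethyl-1,3-dioxolan-4-yl]-3,8,8-trimethyl-9-[(Z)-2-methylbut-2-enoyloxy]nona-2,6-dienoate | COC(=O)/C=C(\C)C[C@@H](O[Si](C)(C)C(C)(C)C)/C=C/C(C)(C)[C@H](OC(=O)/C(C)=C\C)[C@@H]1COC(C)(C)O1 | intermediate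
13 | carboxylic acid of 12 | OC(=O)/C=C(\C)C[C@@H](O[Si](C)(C)C(C)(C)C)/C=C/C(C)(C)[C@H](OC(=O)/C(C)=C\C)[C@@H]1COC(C)(C)O1 | intermediate
14 | acid chloride of 13 | ClC(=O)/C=C(\C)C[C@@H](O[Si](C)(C)C(C)(C)C)/C=C/C(C)(C)[C@H](OC(=O)/C(C)=C\C)[C@@H]1COC(C)(C)O1 | intermediate
15 | vinylketene (C10 ketene carbon, C3 isopropenyl-type methylene) | O=C=CC(=C)C[C@@H](O[Si](C)(C)C(C)(C)C)/C=C/C(C)(C)[C@H](OC(=O)/C(C)=C\C)[C@@H]1COC(C)(C)O1 | intermediate
16 | bicyclo[3.1.1]heptanone with C10 as ketone bridge, exocyclic methylene at C3, (1R)-OTBS cis to the C10 bridge, C5 chain anti to the C1–C3 bridge; C4, C5, C11 as in 28; chain as in 6 | C/C=C(/C)C(=O)O[C@H]([C@@H]1COC(C)(C)O1)C(C)(C)[C@@H]2[C@H]3[C@H](O[Si](C)(C)C(C)(C)C)CC(=C)[C@@H]2C3=O | intermediate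
17 | C10 methylene analogue of 16 (two exocyclic methylenes, C3 and C10) | C/C=C(/C)C(=O)O[C@H]([C@@H]1COC(C)(C)O1)C(C)(C)[C@@H]2[C@H]3[C@H](O[Si](C)(C)C(C)(C)C)CC(=C)[C@@H]2C3=C | intermediate
18 | (1R)-alcohol from 17 | C/C=C(/C)C(=O)O[C@H]([C@@H]1COC(C)(C)O1)C(C)(C)[C@@H]2[C@H]3[C@H](O)CC(=C)[C@@H]2C3=C | intermediate
19 | C1 ketone with C3 exocyclic methylene (deconjugated) | C/C=C(/C)C(=O)O[C@H]([C@@H]1COC(C)(C)O1)C(C)(C)[C@@H]2[C@H]3C(=O)CC(=C)[C@@H]2C3=C | intermediate
20 | 4-methyl-6-methylenebicyclo[3.1.1]hept-3-en-2-one (C1 ketone, C2=C3, C10 methylene) with the C5 chain as in 6 | C/C=C(/C)C(=O)O[C@H]([C@@H]1COC(C)(C)O1)C(C)(C)[C@@H]2[C@H]3C(=O)C=C(C)[C@@H]2C3=C | intermediate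
21 | (7S,8S)-C7 angelate C8,C9 diol of the enone | C/C=C(/C)C(=O)O[C@H]([C@@H](O)CO)C(C)(C)[C@@H]1[C@H]2C(=O)C=C(C)[C@@H]1C2=C | intermediate
22 | C9 triethylsilyl ether of 21 | C/C=C(/C)C(=O)O[C@H]([C@@H](O)CO[Si](CC)(CC)CC)C(C)(C)[C@@H]1[C@H]2C(=O)C=C(C)[C@@H]1C2=C | intermediate
23 | (R)-2-methylbutanoic acid | CC[C@@H](C)C(=O)O | starting material
24 | (R)-2-methylbutanoic 2,4,6-trichlorobenzoic anhydride | CC[C@@H](C)C(=O)OC(=O)c1c(Cl)cc(Cl)cc1Cl | intermediate
25 | C7 angelate, C8 (R)-2-methylbutanoate, C9 triethylsilyl ether | C/C=C(/C)C(=O)O[C@H]([C@@H](OC(=O)[C@H](C)CC)CO[Si](CC)(CC)CC)C(C)(C)[C@@H]1[C@H]2C(=O)C=C(C)[C@@H]1C2=C | intermediate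
26 | C9 aldehyde, 9,10-seco precursor with C10 methylene and both esters | C/C=C(/C)C(=O)O[C@H]([C@@H](OC(=O)[C@H](C)CC)C=O)C(C)(C)[C@@H]1[C@H]2C(=O)C=C(C)[C@@H]1C2=C | intermediate
27 | C10 alkylchromium dichloride, chromium on the face of the C5 chain | C/C=C(/C)C(=O)O[C@H]([C@@H](OC(=O)[C@H](C)CC)C=O)C(C)(C)[C@@H]1[C@H]2C(=O)C=C(C)[C@@H]1[C@@]2(C)[Cr](Cl)Cl | intermediate
28 | CNP0206166.1, (4R,5S,7S,8S,9S,10R,11R)-7-angeloyloxy-9-hydroxy-8-[(R)-2-methylbutanoyloxy]longipin-2-en-1-one | C/C=C(/C)C(=O)O[C@@H]1[C@@H](OC(=O)[C@H](C)CC)[C@@H](O)[C@@]2(C)[C@@H]3C(=O)C=C(C)[C@H]2[C@@H]3C1(C)C | target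

Total step count: 15. Longest linear sequence: 14 (steps 1–3 and 5–15; step 4 is a side branch).

Steps most likely to fail

Step 15. The tertiary C10 radical may be quenched by a second hydrogen-atom transfer (net hydrogenation) before chromium traps it. The silane may also reduce the aldehyde, or the chromium alkoxide may trigger migration of the C8 acyl group. The fallback sets out from 26 and comes back at 28, and it separates hydrogen-atom transfer from C–C bond formation. Cobalt-mediated Markovnikov hydroiodination (Co(acac)2, tBuOOH, Et3SiH, CH2I2) should give the tertiary C10 iodide F1, either epimer being usable. An excess of CrCl2 in DMF, free of any hydride source, should then reduce the C–I bond to the same C10 organochromium and close the ring in a halide-based Nozaki–Hiyama–Kishi-type reaction.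

Step 7. Because the alkene is only 1,2-disubstituted, closure may take the fused bicyclo[3.2.0] sense. The C1 stereocentre may give poor facial selectivity, and the ketene may dimerise. The fallback sets out from 13 and comes back at 16 and replaces the ketene by a more electrophilic, more polarised cumulene that reacts at lower temperature. Amide coupling with pyrrolidine gives the pyrrolidine amide F2. Tf2O and 2,4,6-collidine in CH2Cl2 convert it through a vinyl keteniminium ion into the cyclobutaniminium triflate F3, and aqueous NaHCO3 hydrolyses this to 16.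

Step 1. The inherent Felkin preference of the transient alpha-alkoxy aldehyde opposes the catalyst, so facial selectivity at C7 may be poor, and the transient aldehyde may epimerise at C8. The fallback sets out from 1 and comes back at 3 and sets C7 by substrate-controlled hydride delivery instead of catalyst-controlled C–C bond formation. Swern oxidation gives (S)-glyceraldehyde acetonide F4. Barbier reverse prenylation (prenyl bromide, Zn, aqueous NH4Cl/THF) gives mainly the 7R alcohol F5, and Dess–Martin oxidation gives the ketone F6. Felkin–Anh reduction with LiBH(s-Bu)3 in THF at −78 °C should then deliver the syn alcohol 3.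

Further compounds
F1 | step 15 | tertiary C10 iodide of 26 (C10 epimers) | C/C=C(/C)C(=O)O[C@H]([C@@H](OC(=O)[C@H](C)CC)C=O)C(C)(C)[C@@H]1[C@H]2C(=O)C=C(C)[C@@H]1C2(C)I
F2 | step 7 | pyrrolidine amide of 13 | O=C(N1CCCC1)/C=C(\C)C[C@@H](O[Si](C)(C)C(C)(C)C)/C=C/C(C)(C)[C@H](OC(=O)/C(C)=C\C)[C@@H]2COC(C)(C)O2
F3 | step 7 | C10 cyclobutaniminium triflate | C/C=C(/C)C(=O)O[C@H]([C@@H]1COC(C)(C)O1)C(C)(C)[C@@H]2[C@H]3[C@H](O[Si](C)(C)C(C)(C)C)CC(=C)[C@@H]2C3=[N+]4CCCC4.[O-]S(=O)(=O)C(F)(F)F
F4 | step 1 | (S)-2,2-dimethyl-1,3-dioxolane-4-carbaldehyde | O=C[C@@H]1COC(C)(C)O1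
F5 | step 1 | (1R)-1-[(4S)-2,2-dimethyl-1,3-dioxolan-4-yl]-2,2-dimethylbut-3-en-1-ol | C=CC(C)(C)[C@@H](O)[C@@H]1COC(C)(C)O1
F6 | step 1 | 1-[(4S)-2,2-dimethyl-1,3-dioxolan-4-yl]-2,2-dimethylbut-3-en-1-one | C=CC(C)(C)C(=O)[C@@H]1COC(C)(C)O1
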